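**Retrosynthetic overview**
- Ring B, the central benzene, carries the diaryl-ether oxygen and the free phenol oxygen para to each other. The depside ester oxygen sits next to the ether carbon, there is one CH, and the lactone carboxyl carbon and the benzylic CH2 carbon are adjacent. This is the substituent pattern that thermolysis of a 3-alkoxy-4-alkenyl-4-hydroxycyclobutenone produces.
- Late disconnections, in order: the seven-membered depsidone ester C–O bond, the isopropyl ether, the spiro acyloxy-ketal lactone (set by equilibration), and the diaryl ether. These lead back to a ring B hydroquinone and a ring A 8-bromoisocoumarin, which masks both the keto and the carboxyl group.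
- The hydroquinone comes from a cyclobutenone carbinol, made from isopropyl semisquarate and an E-alkenylmagnesium. The alkenyl iodide comes from syn stannylcupration of an ynoate, itself built from the (R)-lactone, a propargyl unit and Boc2O.
- Order of ring formation: oxane, ring B (electrocyclisation), temporary isocoumarin ring on ring A, spirolactone ring, seven-membered ring.

Key step: step 10

Remark: on an oxane chair with the methyl group equatorial, the spiro carbon of the target has its acyloxy oxygen axial and its benzylic CH2 equatorial. It is therefore assumed to be the anomerically stabilised, thermodynamic epimer and is set by acid equilibration. The methyl ketal carbon and the cyclobutenone carbinol carbon are carried as mixtures because both are erased later.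

**Step 1**
Reactants: 1 diisopropyl squarate
Product: 3 3-isopropoxycyclobut-3-ene-1,2-dione (isopropyl semisquarate), via 4-hydroxy-2,3-diisopropoxycyclobut-2-enone 2 (not isolated)
Conditions: LiAlH(OtBu)3, THF, −78 → −20 °C; then 2 M HCl, CH2Cl2, rt
Reagents that add atoms: water, O
Why: The bulky, mild aluminium hydride reduces one squarate carbonyl 1,2 and stops at carbinol 2, and acid-catalysed allylic ionisation and hydrolysis of the vinylogous ester (the usual squarate-to-cyclobutenedione transposition) then expels isopropanol.

**Step 2**
Reactants: 4 ethyl 5-oxohexanoate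
Product: 5 ethyl (5R)-5-hydroxyhexanoate
Conditions: Lactobacillus kefir alcohol dehydrogenase, NADP+ (cat.), MgCl2 (cat.), iPrOH, phosphate buffer pH 7, 30 °C
Reagents that add atoms: none
Why: In this biocatalytic anti-Prelog ketone reduction the enzyme pocket delivers hydride to one face of the methyl ketone and so sets the (R) carbinol centre, while the ester is untouched and isopropanol recycles the cofactor.

**Step 3**
Reactants: 5 ethyl (5R)-5-hydroxyhexanoate
Product: 6 (6R)-6-methyloxan-2-one
Conditions: TsOH·H2O (cat.), PhMe, 80 °C, EtOH distilled off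
Reagents that add atoms: none
Why: Acid-catalysed lactonisation (intramolecular transesterification) exchanges only the acyl–oxygen bond, so the C–O bond at the stereocentre stays intact and the (R) configuration is kept.

**Step 4**
Reactants: 6 (6R)-6-methyloxan-2-one; 7 propargyl bromide
Product: 9 (6R)-6-methyl-2-(prop-2-yn-1-yl)oxan-2-ol (lactol and anomer mixture), via allenylmagnesium bromide 8 (not isolated)
Conditions: 7, Mg, HgCl2 (cat.), Et2O, 0 °C; then 6, Et2O, −78 °C; H2O quench at −78 °C
Reagents that add atoms: none
Why: In this Grignard addition to a lactone the allenylmagnesium reagent reacts through its γ-carbon (SE2′) and delivers a propargyl group, and at −78 °C the cyclic magnesium hemiketal does not collapse, which holds back a second addition.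

**Step 5**
Reactants: 9 (6R)-6-methyl-2-(prop-2-yn-1-yl)oxan-2-ol
Product: 10 (6R)-2-methoxy-6-methyl-2-(prop-2-yn-1-yl)oxane (ketal centre unassigned)
Conditions: MeOH, PPTS (cat.), 3 Å MS, rt
Reagents that add atoms: methanol, CO
Why: Acid-catalysed ketalisation of the lactol through the cyclic oxocarbenium ion replaces OH by OMe under acidity too weak to touch the alkyne or the remote stereocentre, and the new centre needs no control.

**Step 6**
Reactants: 10 (6R)-2-methoxy-6-methyl-2-(prop-2-yn-1-yl)oxane
Product: 12 tert-butyl 4-[(6R)-2-methoxy-6-methyloxan-2-yl]but-2-ynoate, via lithium acetylide 11 (not isolated)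
Conditions: n-BuLi, THF, −78 °C; Boc2O, −78 °C; AcOH quench at −78 °C
Reagents that add atoms: di-tert-butyl dicarbonate, CC(C)(C)OC(=O)OC(=O)OC(C)(C)C
Why: C-acylation of a lithium acetylide with Boc2O is a standard route to tert-butyl alkynoates, the cold acid quench prevents alkoxide-induced alkyne-to-allene isomerisation, and the tert-butyl ester is chosen because it resists organomagnesium reagents and leaves later under acid.

**Step 7**
Reactants: 12 tert-butyl 4-[(6R)-2-methoxy-6-methyloxan-2-yl]but-2-ynoate
Product: 14 tert-butyl (2E)-4-[(6R)-2-methoxy-6-methyloxan-2-yl]-3-(tributylstannyl)but-2-enoate, via alkenylcopper adduct 13 (not isolated)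
Conditions: Bu3SnH, LDA, THF, 0 °C; CuBr·SMe2, −78 °C; then 12, MeOH, THF, −78 °C
Reagents that add atoms: tributyltin hydride, CCCC[SnH](CCCC)CCCC
Why: Stannylcupration of an alkynoate is a syn addition that puts tin on the β-carbon and copper on the α-carbon, and methanol present at −78 °C protonates 13 before it can isomerise through the allenoate, so tin and ester end up trans under non-acidic conditions that spare the ketal (hot NaI/AcOH hydroiodination would spare neither the ketal nor this geometry).

**Step 8**
Reactants: 14 tert-butyl (2E)-4-[(6R)-2-methoxy-6-methyloxan-2-yl]-3-(tributylstannyl)but-2-enoate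
Product: 15 tert-butyl (2E)-3-iodo-4-[(6R)-2-methoxy-6-methyloxan-2-yl]but-2-enoate (iodine and ester trans)
Conditions: I2, CH2Cl2, 0 °C
Reagents that add atoms: iodine, II
Why: Iododestannylation is an electrophilic ipso substitution at the C–Sn bond that proceeds with retention of alkene geometry and is brief and mild enough for the ketal.

**Step 9**
Reactants: 15 tert-butyl (2E)-3-iodo-4-[(6R)-2-methoxy-6-methyloxan-2-yl]but-2-enoate; 3 3-isopropoxycyclobut-3-ene-1,2-dione
Product: 17 tert-butyl (2E)-3-(1-hydroxy-2-isopropoxy-4-oxocyclobut-2-en-1-yl)-4-[(6R)-2-methoxy-6-methyloxan-2-yl]but-2-enoate (ring carbon and ester trans; carbinol and ketal centres unassigned), via alkenylmagnesium chloride 16 (not isolated)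
Conditions: iPrMgCl·LiCl, THF, −78 → −40 °C; then 3, THF, −78 °C; pH 7 buffer at −78 °C
Reagents that add atoms: none
Why: Iodine–magnesium exchange with the turbo-Grignard reagent is fast on an acceptor-substituted alkenyl iodide, tolerates the tert-butyl ester and keeps the geometry at low temperature, the alkenylmagnesium then adds 1,2 to the carbonyl next to the isopropoxy carbon because the other carbonyl is a deactivated vinylogous ester, and with alkoxide and ester trans no butenolide can form.

**Step 10**
Reactants: 17 tert-butyl (2E)-3-(1-hydroxy-2-isopropoxy-4-oxocyclobut-2-en-1-yl)-4-[(6R)-2-methoxy-6-methyloxan-2-yl]but-2-enoate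
Product: 20 tert-butyl 3,6-dihydroxy-4-isopropoxy-2-{[(6R)-2-methoxy-6-methyloxan-2-yl]methyl}benzoate (ring B hydroquinone), via dienylketene 18 (not isolated), via cyclohexadienone 19 (not isolated)
Conditions: PhMe (degassed, 0.01 M), 110 °C, Ar, base-washed glassware
Reagents that add atoms: none
Why: Heat breaks the bond between the carbonyl carbon and the carbinol carbon of the four-membered ring in a conrotatory four-electron electrocyclic opening, in which the donor hydroxyl rotates away from the breaking bond and the acceptor-substituted alkenyl arm rotates towards it, so dienylketene 18 forms with its ketene carbon beside the ester-bearing alkene carbon. A disrotatory six-electron electrocyclisation joins these two carbons, making the ring B bond between the future phenol carbon and the carboxyl-bearing carbon and closing ring B as a six-membered carbocycle, and dienone 19, a cyclic β-keto ester, enolises at once to hydroquinone 20. The closest known reaction type is the thermal ring expansion of squarate-derived 4-alkenyl-4-hydroxycyclobutenones to hydroquinones (the alkenyl variant of the Moore rearrangement). No stereocentre is formed: the carbinol centre vanishes, the ketal centre stays an inconsequential mixture and the (R) centre is remote and untouched. The step needs torquoselectivity and ring closure faster than ketene capture; the first follows from the outward preference of an oxygen donor, the second from the E alkene, which leaves only hydrogen on the inner side of the closing terminus and keeps the ester away from the hydroxyl (the Z isomer would lactonise to a spirobutenolide that cannot close), and from the isopropoxydiene pushing electron density onto the ester α-carbon towards the electrophilic ketene carbon. The positions of all five substituents follow from the connectivity of 17, and neutral, dilute, oxygen-free conditions protect the methyl ketal and the air-sensitive product.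

**Step 11**
Reactants: 21 3,5-dibromoanisole
Product: 23 methyl 2,6-dibromo-4-methoxybenzoate, via 2,6-dibromo-4-methoxyphenyllithium 22 (not isolated)
Conditions: LDA, THF, −78 °C; ClCO2Me, −78 °C → rt
Reagents that add atoms: methyl chloroformate, COC(=O)Cl
Why: In this deprotonative lithiation LDA removes the most acidic ring proton, the one flanked by both bromines, and the aryllithium is stable at −78 °C and is acylated by the chloroformate.

**Step 12**
Reactants: 23 methyl 2,6-dibromo-4-methoxybenzoate; 24 hept-1-yne
Product: 25 methyl 2-bromo-6-(hept-1-yn-1-yl)-4-methoxybenzoate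
Conditions: PdCl2(PPh3)2 (cat.), CuI (cat.), Et3N, DMF, 60 °C, 24 as limiting reagent
Reagents that add atoms: none
Why: In this Sonogashira coupling the two ester-activated C–Br bonds are equivalent, so a deficit of alkyne should favour monoalkynylation and unreacted 23 can be recovered.

**Step 13**
Reactants: 25 methyl 2-bromo-6-(hept-1-yn-1-yl)-4-methoxybenzoate
Product: 26 8-bromo-6-methoxy-3-pentyl-1H-isochromen-1-one
Conditions: AgOCOCF3 (cat.), TFA, CH2Cl2, 40 °C
Reagents that add atoms: none
Why: In this silver- and acid-promoted 6-endo-dig cyclisation of an o-alkynylbenzoate the ester carbonyl oxygen attacks the activated distal alkyne carbon and trifluoroacetate removes the methyl group, giving an enol lactone that stores the 2-oxoheptyl ketone and the carboxyl group without an acidic CH2.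

**Step 14**
Reactants: 20 ring B hydroquinone; 26 8-bromo-6-methoxy-3-pentyl-1H-isochromen-1-one
Product: 27 tert-butyl 6-hydroxy-4-isopropoxy-3-[(6-methoxy-1-oxo-3-pentyl-1H-isochromen-8-yl)oxy]-2-{[(6R)-2-methoxy-6-methyloxan-2-yl]methyl}benzoate
Conditions: CuI (cat.), picolinic acid (cat.), K3PO4, 4 Å MS, DMSO (degassed), 85 °C, Ar
Reagents that add atoms: none
Why: This is an Ullmann diaryl ether synthesis under ligand-accelerated copper catalysis suited to ortho-substituted partners, in which the C–Br bond is activated by the neighbouring lactone carbonyl, the hydroxyl beside the side chain is the more nucleophilic one because the other is hydrogen-bonded to and conjugated with the tert-butyl ester, and forming the ether before any acid step stops this hydroxyl from capturing the ketal carbon as a dihydrobenzofuran spiroketal.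

**Step 15**
Reactants: 27 diaryl ether
Product: 28 (3S,6'R)-8-hydroxy-6-isopropoxy-5-[(6-methoxy-1-oxo-3-pentyl-1H-isochromen-8-yl)oxy]-6'-methylspiro[isochromane-3,2'-oxan]-1-one
Conditions: TFA, CH2Cl2, 0 °C → rt
Reagents that add atoms: none
Why: Acidolysis of the tert-butyl ester and ionisation of the methyl ketal let the carboxyl oxygen close onto the oxane ketal carbon (acid-catalysed spirolactonisation, six-membered ring), and because the acyloxy ketal ionises reversibly the spiro centre settles under thermodynamic control with the acyloxy oxygen axial (anomeric effect) and the CH2 and methyl groups equatorial, which is (S) relative to the fixed (R) centre.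

**Step 16**
Reactants: 28 isopropyl ether spirolactone
Product: 29 (3S,6'R)-6,8-dihydroxy-5-[(6-methoxy-1-oxo-3-pentyl-1H-isochromen-8-yl)oxy]-6'-methylspiro[isochromane-3,2'-oxan]-1-one
Conditions: BCl3, CH2Cl2, −78 → 0 °C; then H2O
Reagents that add atoms: none
Why: Boron trichloride dealkylation of an aryl isopropyl ether, a standard phenol unmasking in depsidone chemistry, cleaves the secondary alkyl–oxygen bond while sparing the aryl methyl ether, the diaryl ether and the enol lactone, and any reversible ionisation of the acyloxy ketal should re-close on work-up to the same favoured epimer.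

**Step 17**
Reactants: 29 isocoumarin diphenol
Product: 30 2-{[(3S,6'R)-6,8-dihydroxy-6'-methyl-1-oxospiro[isochromane-3,2'-oxan]-5-yl]oxy}-4-methoxy-6-(2-oxoheptyl)benzoic acid
Conditions: LiOH, THF/H2O (degassed), rt; then 1 M HCl to pH 3, 0 °C
Reagents that add atoms: lithium hydroxide, [Li+].[OH-]
Why: Saponification of the enol lactone frees the carboxylate and, after tautomerisation, the 2-oxoheptyl ketone, the aqueous medium and low temperature disfavour aryl migration between the neighbouring ring B oxygens (Smiles rearrangement), and should hydroxide also open the spirolactone, acidification re-closes it under the same thermodynamic control.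

**Step 18**
Reactants: 30 keto acid
Product: 31 target depsidone (spiro carbon S; methyl-bearing carbon R)
Conditions: DCC, CH2Cl2 (1 mM), 0 °C → rt, no base
Reagents that add atoms: none
Why: Carbodiimide lactonisation is the usual closure of 2-(2-hydroxyaryloxy)benzoic acids to depsidones, only the hydroxyl next to the ether oxygen can reach the activated carboxyl (seven-membered ring) while the other phenol is hydrogen-bonded to the lactone carbonyl and out of reach, and base-free high dilution favours the phenol over the weakly nucleophilic ketone enol.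

**Compound list**
1 | diisopropyl squarate | CC(C)OC1=C(OC(C)C)C(=O)C1=O | starting material
2 | 4-hydroxy-2,3-diisopropoxycyclobut-2-enone | CC(C)OC1=C(OC(C)C)C(O)C1=O | intermediate
3 | 3-isopropoxycyclobut-3-ene-1,2-dione | CC(C)OC1=CC(=O)C1=O | intermediate
4 | ethyl 5-oxohexanoate | CCOC(=O)CCCC(C)=O | starting material
5 | ethyl (5R)-5-hydroxyhexanoate | CCOC(=O)CCC[C@@H](C)O | intermediate
6 | (6R)-6-methyloxan-2-one | C[C@@H]1CCCC(=O)O1 | intermediate
7 | propargyl bromide | BrCC#C | starting material
8 | allenylmagnesium bromide | C=C=C[Mg]Br | intermediate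
9 | (6R)-6-methyl-2-(prop-2-yn-1-yl)oxan-2-ol | C#CCC1(O)CCC[C@@H](C)O1 | intermediate
10 | (6R)-2-methoxy-6-methyl-2-(prop-2-yn-1-yl)oxane | C#CCC1(OC)CCC[C@@H](C)O1 | intermediate
11 | lithium acetylide of 10 | [Li]C#CCC1(OC)CCC[C@@H](C)O1 | intermediate
12 | tert-butyl 4-[(6R)-2-methoxy-6-methyloxan-2-yl]but-2-ynoate | CC(C)(C)OC(=O)C#CCC1(OC)CCC[C@@H](C)O1 | intermediate
13 | α-cuprio-β-stannyl enoate (tin and copper cis) | CCCC[Sn](CCCC)(CCCC)/C(CC1(OC)CCC[C@@H](C)O1)=C(\[Cu])C(=O)OC(C)(C)C | intermediate
14 | tert-butyl (2E)-4-[(6R)-2-methoxy-6-methyloxan-2-yl]-3-(tributylstannyl)but-2-enoate | CCCC[Sn](CCCC)(CCCC)/C(CC1(OC)CCC[C@@H](C)O1)=C/C(=O)OC(C)(C)C | intermediate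
15 | tert-butyl (2E)-3-iodo-4-[(6R)-2-methoxy-6-methyloxan-2-yl]but-2-enoate | I/C(CC1(OC)CCC[C@@H](C)O1)=C/C(=O)OC(C)(C)C | intermediate
16 | alkenylmagnesium chloride from 15 | Cl[Mg]/C(CC1(OC)CCC[C@@H](C)O1)=C/C(=O)OC(C)(C)C | intermediate
17 | tert-butyl (2E)-3-(1-hydroxy-2-isopropoxy-4-oxocyclobut-2-en-1-yl)-4-[(6R)-2-methoxy-6-methyloxan-2-yl]but-2-enoate | O=C1C=C(OC(C)C)C1(O)/C(CC2(OC)CCC[C@@H](C)O2)=C/C(=O)OC(C)(C)C | intermediate
18 | dienylketene (hydroxyl outward, alkenyl arm inward) | O=C=C/C(OC(C)C)=C(/O)\C(CC1(OC)CCC[C@@H](C)O1)=C\C(=O)OC(C)(C)C | intermediate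
19 | 6-(tert-butoxycarbonyl)cyclohexa-2,4-dienone | O=C1C=C(OC(C)C)C(O)=C(CC2(OC)CCC[C@@H](C)O2)C1C(=O)OC(C)(C)C | intermediate
20 | tert-butyl 3,6-dihydroxy-4-isopropoxy-2-{[(6R)-2-methoxy-6-methyloxan-2-yl]methyl}benzoate | CC(C)(C)OC(=O)c1c(O)cc(OC(C)C)c(O)c1CC1(OC)CCC[C@@H](C)O1 | intermediate
21 | 3,5-dibromoanisole | COc1cc(Br)cc(Br)c1 | starting material
22 | 2,6-dibromo-4-methoxyphenyllithium | [Li]c1c(Br)cc(OC)cc1Br | intermediate
23 | methyl 2,6-dibromo-4-methoxybenzoate | COC(=O)c1c(Br)cc(OC)cc1Br | intermediate
24 | hept-1-yne | CCCCCC#C | starting material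
25 | methyl 2-bromo-6-(hept-1-yn-1-yl)-4-methoxybenzoate | CCCCCC#Cc1cc(OC)cc(Br)c1C(=O)OC | intermediate
26 | 8-bromo-6-methoxy-3-pentyl-1H-isochromen-1-one | CCCCCC1=Cc2cc(OC)cc(Br)c2C(=O)O1 | intermediate
27 | diaryl ether (tert-butyl ester, methyl ketal, isopropyl ether, isocoumarin) | CCCCCC1=Cc2cc(OC)cc(Oc3c(OC(C)C)cc(O)c(C(=O)OC(C)(C)C)c3CC3(OC)CCC[C@@H](C)O3)c2C(=O)O1 | intermediate
28 | (3S,6'R)-spirolactone isopropyl ether | CCCCCC1=Cc2cc(OC)cc(Oc3c(OC(C)C)cc(O)c4c3C[C@]3(CCC[C@@H](C)O3)OC4=O)c2C(=O)O1 | intermediate
29 | (3S,6'R)-spirolactone diphenol isocoumarin | CCCCCC1=Cc2cc(OC)cc(Oc3c(O)cc(O)c4c3C[C@]3(CCC[C@@H](C)O3)OC4=O)c2C(=O)O1 | intermediate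
30 | (3S,6'R)-spirolactone keto acid | CCCCCC(=O)Cc1cc(OC)cc(Oc2c(O)cc(O)c3c2C[C@]2(CCC[C@@H](C)O2)OC3=O)c1C(=O)O | intermediate
31 | CNP0301127.1 | CCCCCC(=O)Cc1cc(OC)cc2c1C(=O)Oc1cc(O)c3c(c1O2)C[C@]1(CCC[C@@H](C)O1)OC3=O | target

**Totals**
Total step count: 18.
Longest linear sequence: 14 steps, from 4 to 31 through steps 2–10 and 14–18.

**Steps most likely to fail**

Step 14 (Ullmann ether synthesis).
- What may go wrong: slow copper–phenoxide formation and slow C–O bond formation at an oxygen flanked by two ortho groups, competing arylation of the chelated hydroxyl, hydrodebromination, and copper-assisted air oxidation of the hydroquinone dianion.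
- Fallback: replace the metal-catalysed coupling by a metal-free addition–elimination on an aryl fluoride. It sets out from 20 and 24.
- Purchased 3-bromo-5-fluoroanisole is lithiated with LDA between the two halogens and acylated with methyl chloroformate to methyl 2-bromo-6-fluoro-4-methoxybenzoate F1.
- Sonogashira coupling with 24, now site-selective at the only C–Br bond, gives methyl 2-fluoro-6-(hept-1-yn-1-yl)-4-methoxybenzoate F2.
- The silver/TFA cyclisation gives 8-fluoro-6-methoxy-3-pentyl-1H-isochromen-1-one F3, whose coplanar lactone carbonyl activates the ortho C–F bond.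
- Heating F3 with 20 and Cs2CO3 in degassed DMSO should give 27, where the route is rejoined.

Step 18 (seven-membered lactonisation).
- What may go wrong: capture of the activated carboxyl by the enol of the neighbouring ketone, that is, reversion to the enol lactone (such material can re-enter at step 17), and acyl transfer from the new aryl ester to that enol after closure.
- Fallback: keep the ketone masked as a dithiane through the closure. It sets out from 26 and 20.
- Aqueous ethanolic KOH opens 26 to 2-bromo-4-methoxy-6-(2-oxoheptyl)benzoic acid F4.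
- Propane-1,3-dithiol and BF3·OEt2 give 2-bromo-4-methoxy-6-[(2-pentyl-1,3-dithian-2-yl)methyl]benzoic acid F5.
- Carboxylate-accelerated Ullmann coupling with 20 gives the diaryl ether acid F6.
- TFA gives the spirolactone acid F7, and BCl3 then gives the diphenol acid F8.
- DCC now has no ketone to compete with the phenol and closes the depsidone dithiane F9.
- MeI and CaCO3 in aqueous MeCN hydrolyse the dithiane under near-neutral, non-oxidising conditions to 31.

Step 10 (ring expansion).
- What may go wrong: thermal loss of methanol from the ketal with capture of that carbon by the newly formed ortho hydroxyl, interception of the ketene by hydroxyl groups, and air oxidation during isolation.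
- Fallback: mask the carbinol oxygen first, so that ring B is formed as a monoprotected hydroquinone. It sets out from 17.
- 1-(Trimethylsilyl)imidazole in CH2Cl2 gives the cyclobutenone trimethylsilyl ether F10.
- The same thermolysis, in which the silyloxy group is also an outward-rotating donor, gives the aryl trimethylsilyl ether F11, whose oxygen beside the side chain cannot attack the ketal.
- K2CO3 in MeOH at 0 °C just before the coupling frees 20.

**Further compounds**
F1 | step 14 | methyl 2-bromo-6-fluoro-4-methoxybenzoate | COC(=O)c1c(F)cc(OC)cc1Br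
F2 | step 14 | methyl 2-fluoro-6-(hept-1-yn-1-yl)-4-methoxybenzoate | CCCCCC#Cc1cc(OC)cc(F)c1C(=O)OC
F3 | step 14 | 8-fluoro-6-methoxy-3-pentyl-1H-isochromen-1-one | CCCCCC1=Cc2cc(OC)cc(F)c2C(=O)O1
F4 | step 18 | 2-bromo-4-methoxy-6-(2-oxoheptyl)benzoic acid | CCCCCC(=O)Cc1cc(OC)cc(Br)c1C(=O)O
F5 | step 18 | 2-bromo-4-methoxy-6-[(2-pentyl-1,3-dithian-2-yl)methyl]benzoic acid | CCCCCC1(Cc2cc(OC)cc(Br)c2C(=O)O)SCCCS1
F6 | step 18 | diaryl ether acid (dithiane, tert-butyl ester, methyl ketal, isopropyl ether) | CCCCCC1(Cc2cc(OC)cc(Oc3c(OC(C)C)cc(O)c(C(=O)OC(C)(C)C)c3CC3(OC)CCC[C@@H](C)O3)c2C(=O)O)SCCCS1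
F7 | step 18 | (3S,6'R)-spirolactone acid (dithiane, isopropyl ether) | CCCCCC1(Cc2cc(OC)cc(Oc3c(OC(C)C)cc(O)c4c3C[C@]3(CCC[C@@H](C)O3)OC4=O)c2C(=O)O)SCCCS1
F8 | step 18 | (3S,6'R)-spirolactone diphenol acid (dithiane) | CCCCCC1(Cc2cc(OC)cc(Oc3c(O)cc(O)c4c3C[C@]3(CCC[C@@H](C)O3)OC4=O)c2C(=O)O)SCCCS1
F9 | step 18 | depsidone dithiane | CCCCCC1(Cc2cc(OC)cc3c2C(=O)Oc2cc(O)c4c(c2O3)C[C@]2(CCC[C@@H](C)O2)OC4=O)SCCCS1
F10 | step 10 | trimethylsilyl ether of 17 | O=C1C=C(OC(C)C)C1(O[Si](C)(C)C)/C(CC2(OC)CCC[C@@H](C)O2)=C/C(=O)OC(C)(C)C
F11 | step 10 | tert-butyl 6-hydroxy-4-isopropoxy-2-{[(6R)-2-methoxy-6-methyloxan-2-yl]methyl}-3-(trimethylsilyloxy)benzoate | CC(C)(C)OC(=O)c1c(O)cc(OC(C)C)c(O[Si](C)(C)C)c1CC1(OC)CCC[C@@H](C)O1
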